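**Retrosynthetic overview**
1. The nitrogen ring closes last: the C1=N bond forms by condensation of an (R)-primary amine with an ortho-acetyl group, so no electrophilic cyclisation regiochemistry arises.
2. The biaryl C7–C1′ bond comes from a Suzuki–Miyaura coupling (Pd(OAc)2/SPhos) of an aryl chloride with (4,5-dimethoxy-2-methylnaphthalen-1-yl)boronic acid.
3. The acetyl group comes from an aryl triflate (Stille coupling with a 1-ethoxyvinyl stannane); C-3 is set on the prochiral arylacetone by an (R)-selective ω-transaminase.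
4. The arylacetone comes from 3-chloro-2-methoxyphenol by O-allylation, Claisen rearrangement, triflation and Wacker oxidation.
5. Ring order: the second naphthalene ring is built first (directed ortho-metalation/methallylation of N,N-diethyl-2-methoxybenzamide, then anionic annulation); the isoquinoline benzene ring is bought; the nitrogen ring is formed last.

Assumption: the SMILES defines only C-3 (R) and leaves the hindered biaryl axis undefined, so the route controls C-3 and carries both atropo-diastereomers formed in step 14 (separable by HPLC at the end if one is wanted).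

**Fragment A: naphthalene boronic acid**

Step 1
Reactants: 1 2-methoxybenzoyl chloride
Product: 2 N,N-diethyl-2-methoxybenzamide
Conditions: Et2NH (1.2 equiv), 2 M aq NaOH, CH2Cl2, 0 °C → rt
Reagents that add atoms: diethylamine, CCNCC
Why: Schotten–Baumann N-acylation of a secondary amine by an acid chloride is fast and clean and installs the amide used as ortho-directing group.

Step 2
Reactants: 2 N,N-diethyl-2-methoxybenzamide; 3 3-bromo-2-methylprop-1-ene
Product: 6 N,N-diethyl-2-methoxy-6-(2-methylprop-2-en-1-yl)benzamide, via aryllithium 4 (not isolated), via arylmagnesium bromide 5 (not isolated)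
Conditions: s-BuLi, TMEDA, THF, −78 °C; MgBr2·OEt2, −78 °C; 3, −78 °C → rt
Reagents that add atoms: none
Why: Directed ortho-metalation, in which the tertiary amide outranks the methoxy group so that C-6 is lithiated, followed by transmetalation to magnesium and clean allylation by the allylic bromide.

Step 3
Reactants: 6 N,N-diethyl-2-methoxy-6-(2-methylprop-2-en-1-yl)benzamide
Product: 7 8-methoxy-3-methylnaphthalen-1-ol
Conditions: LiN(i-Pr)2 (2.2 equiv), THF, −78 °C → rt; aq HCl
Reagents that add atoms: none
Why: Anionic ring annulation (intramolecular acylation): benzylic–allylic deprotonation gives a delocalised anion whose terminal carbon attacks the neighbouring amide, diethylamide is expelled and enolisation aromatises the new ring.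

Step 4
Reactants: 7 8-methoxy-3-methylnaphthalen-1-ol
Product: 8 1,8-dimethoxy-3-methylnaphthalene
Conditions: MeI, K2CO3, DMF, 40 °C
Reagents that add atoms: iodomethane, CI
Why: Williamson O-methylation of the naphtholate.

Step 5
Reactants: 8 1,8-dimethoxy-3-methylnaphthalene
Product: 9 1-bromo-4,5-dimethoxy-2-methylnaphthalene
Conditions: NBS (1.0 equiv), MeCN, 0 °C → rt, dark
Reagents that add atoms: N-bromosuccinimide, O=C1CCC(=O)N1Br
Why: Electrophilic aromatic bromination at C-4, the α-position para to the C-1 methoxy group and ortho to the methyl group and therefore the most activated site.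

Step 6
Reactants: 9 1-bromo-4,5-dimethoxy-2-methylnaphthalene
Product: 12 (4,5-dimethoxy-2-methylnaphthalen-1-yl)boronic acid, via naphthyllithium 10 (not isolated), via lithium aryltrimethoxyborate 11 (not isolated)
Conditions: n-BuLi, THF, −78 °C; B(OMe)3, −78 °C → rt; 1 M aq HCl
Reagents that add atoms: trimethyl borate, COB(OC)OC; water, O
Why: Bromine–lithium exchange, borylation of the aryllithium and acidic hydrolysis of the borate is the standard arylboronic acid synthesis.

**Fragment B: chiral amine and acetyl group**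

Step 7
Reactants: 13 3-chloro-2-methoxyphenol; 14 3-bromoprop-1-ene
Product: 15 1-chloro-2-methoxy-3-(prop-2-en-1-yloxy)benzene
Conditions: K2CO3, acetone, reflux
Reagents that add atoms: none
Why: Williamson ether synthesis on a phenoxide with a reactive allylic bromide.

Step 8
Reactants: 15 1-chloro-2-methoxy-3-(prop-2-en-1-yloxy)benzene
Product: 16 3-chloro-2-methoxy-6-(prop-2-en-1-yl)phenol
Conditions: N,N-diethylaniline, 190 °C
Reagents that add atoms: none
Why: Aromatic Claisen rearrangement; the [3,3] shift delivers the allyl group to the only free ortho position, and rearomatisation gives the phenol with the 1,2,3,4-substitution pattern of the target.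

Step 9
Reactants: 16 3-chloro-2-methoxy-6-(prop-2-en-1-yl)phenol
Product: 17 3-chloro-2-methoxy-6-(prop-2-en-1-yl)phenyl trifluoromethanesulfonate
Conditions: Tf2O, pyridine, CH2Cl2, 0 °C
Reagents that add atoms: trifluoromethanesulfonic anhydride, O=S(=O)(OS(=O)(=O)C(F)(F)F)C(F)(F)F
Why: O-Sulfonylation turns the phenol into a cross-coupling handle and stops the benzofuran formation a free ortho-phenol would give in the next step.

Step 10
Reactants: 17 3-chloro-2-methoxy-6-(prop-2-en-1-yl)phenyl trifluoromethanesulfonate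
Product: 18 3-chloro-2-methoxy-6-(2-oxopropyl)phenyl trifluoromethanesulfonate
Conditions: PdCl2 (10 mol %), CuCl (1 equiv), O2 (1 atm), DMF/H2O 7:1, rt
Reagents that add atoms: water, O
Why: Tsuji–Wacker oxidation: water adds to the PdCl2-activated terminal alkene at the internal carbon to give the methyl ketone, CuCl/O2 reoxidise zerovalent palladium, and the triflate and chloride are inert without phosphine.

Step 11
Reactants: 18 3-chloro-2-methoxy-6-(2-oxopropyl)phenyl trifluoromethanesulfonate
Product: 19 6-[(2R)-2-aminopropyl]-3-chloro-2-methoxyphenyl trifluoromethanesulfonate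
Conditions: (R)-selective ω-transaminase (amine transaminase), pyridoxal 5′-phosphate (1 mM), i-PrNH2 (1 M), triethanolamine buffer pH 8.0, DMSO (20% v/v), 35 °C, N2 sweep; extract at pH 10
Reagents that add atoms: isopropylamine, CC(C)N
Why: Asymmetric biocatalytic transamination: the enzyme binds methyl in its small pocket and the arylmethyl group in its large pocket and delivers nitrogen to one face of the ketone, setting C-3 as (R) (typically >99% ee), with excess amine donor and acetone removal driving the equilibrium.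

Step 12
Reactants: 19 6-[(2R)-2-aminopropyl]-3-chloro-2-methoxyphenyl trifluoromethanesulfonate
Product: 20 6-[(2R)-2-[(tert-butoxycarbonyl)amino]propyl]-3-chloro-2-methoxyphenyl trifluoromethanesulfonate
Conditions: Boc2O, Et3N, CH2Cl2, rt (crude amine used directly)
Reagents that add atoms: di-tert-butyl dicarbonate, CC(C)(C)OC(=O)OC(=O)OC(C)(C)C
Why: Carbamate protection of the amine prevents N-arylation and attack on the triflate in the coupling steps.

Step 13
Reactants: 20 6-[(2R)-2-[(tert-butoxycarbonyl)amino]propyl]-3-chloro-2-methoxyphenyl trifluoromethanesulfonate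
Product: 22 tert-butyl N-[(2R)-1-(2-acetyl-4-chloro-3-methoxyphenyl)propan-2-yl]carbamate, via enol ether 21 (not isolated)
Conditions: tributyl(1-ethoxyvinyl)stannane, Pd(PPh3)4 (10 mol %), LiCl (3 equiv), 1,4-dioxane, 100 °C; then 1 M aq HCl, THF, rt, 30 min
Reagents that add atoms: tributyl(1-ethoxyvinyl)stannane, CCCC[Sn](CCCC)(CCCC)C(=C)OCC; water, O
Why: Stille coupling: Pd(PPh3)4 inserts into the C–OTf bond only (the aryl chloride is inert to it), LiCl assists transmetalation, and mild aqueous acid unmasks the enol ether as the acetyl group while the Boc group stays.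

**Convergent end game**

Step 14
Reactants: 22 tert-butyl N-[(2R)-1-(2-acetyl-4-chloro-3-methoxyphenyl)propan-2-yl]carbamate; 12 (4,5-dimethoxy-2-methylnaphthalen-1-yl)boronic acid (1.5 equiv)
Product: 23 tert-butyl N-[(2R)-1-[2-acetyl-4-(4,5-dimethoxy-2-methylnaphthalen-1-yl)-3-methoxyphenyl]propan-2-yl]carbamate
Conditions: Pd(OAc)2 (5 mol %), SPhos (10 mol %), K3PO4, toluene/H2O 10:1, 100 °C
Reagents that add atoms: none
Why: Suzuki–Miyaura coupling: Pd(OAc)2/SPhos activates the aryl chloride and tolerates three ortho substituents, the carbamate and ketone are inert to K3PO4, and the axis forms as both atropo-diastereomers.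

Step 15
Reactants: 23 tert-butyl N-[(2R)-1-[2-acetyl-4-(4,5-dimethoxy-2-methylnaphthalen-1-yl)-3-methoxyphenyl]propan-2-yl]carbamate
Product: 25 (3R)-7-(4,5-dimethoxy-2-methylnaphthalen-1-yl)-8-methoxy-1,3-dimethyl-3,4-dihydroisoquinoline, via amino ketone 24 (not isolated)
Conditions: 4 M HCl in 1,4-dioxane, rt; then sat. aq NaHCO3, CH2Cl2, rt
Reagents that add atoms: none
Why: Acidolysis removes the Boc group and, on neutralisation, the free amine condenses with the ortho-acetyl group (intramolecular ketimine formation, six-membered ring) without touching C-3.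

**Compound list**

1 | 2-methoxybenzoyl chloride | COc1ccccc1C(Cl)=O | starting material
2 | N,N-diethyl-2-methoxybenzamide | CCN(CC)C(=O)c1ccccc1OC | intermediate
3 | 3-bromo-2-methylprop-1-ene | CC(=C)CBr | starting material
4 | [2-(diethylcarbamoyl)-3-methoxyphenyl]lithium | [Li]c1cccc(OC)c1C(=O)N(CC)CC | intermediate
5 | bromo[2-(diethylcarbamoyl)-3-methoxyphenyl]magnesium | Br[Mg]c1cccc(OC)c1C(=O)N(CC)CC | intermediate
6 | N,N-diethyl-2-methoxy-6-(2-methylprop-2-en-1-yl)benzamide | CCN(CC)C(=O)c1c(OC)cccc1CC(C)=C | intermediate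
7 | 8-methoxy-3-methylnaphthalen-1-ol | COc1cccc2cc(C)cc(O)c12 | intermediate
8 | 1,8-dimethoxy-3-methylnaphthalene | COc1cccc2cc(C)cc(OC)c12 | intermediate
9 | 1-bromo-4,5-dimethoxy-2-methylnaphthalene | Brc1c(C)cc(OC)c2c(OC)cccc12 | intermediate
10 | (4,5-dimethoxy-2-methylnaphthalen-1-yl)lithium | [Li]c1c(C)cc(OC)c2c(OC)cccc12 | intermediate
11 | lithium (4,5-dimethoxy-2-methylnaphthalen-1-yl)trimethoxyborate | [Li+].CO[B-](OC)(OC)c1c(C)cc(OC)c2c(OC)cccc12 | intermediate
12 | (4,5-dimethoxy-2-methylnaphthalen-1-yl)boronic acid | OB(O)c1c(C)cc(OC)c2c(OC)cccc12 | intermediate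
13 | 3-chloro-2-methoxyphenol | COc1c(O)cccc1Cl | starting material
14 | 3-bromoprop-1-ene (allyl bromide) | C=CCBr | starting material
15 | 1-chloro-2-methoxy-3-(prop-2-en-1-yloxy)benzene | COc1c(OCC=C)cccc1Cl | intermediate
16 | 3-chloro-2-methoxy-6-(prop-2-en-1-yl)phenol | COc1c(O)c(CC=C)ccc1Cl | intermediate
17 | 3-chloro-2-methoxy-6-(prop-2-en-1-yl)phenyl trifluoromethanesulfonate | COc1c(OS(=O)(=O)C(F)(F)F)c(CC=C)ccc1Cl | intermediate
18 | 3-chloro-2-methoxy-6-(2-oxopropyl)phenyl trifluoromethanesulfonate | COc1c(OS(=O)(=O)C(F)(F)F)c(CC(C)=O)ccc1Cl | intermediate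
19 | 6-[(2R)-2-aminopropyl]-3-chloro-2-methoxyphenyl trifluoromethanesulfonate | COc1c(OS(=O)(=O)C(F)(F)F)c(C[C@@H](C)N)ccc1Cl | intermediate
20 | 6-[(2R)-2-[(tert-butoxycarbonyl)amino]propyl]-3-chloro-2-methoxyphenyl trifluoromethanesulfonate | COc1c(OS(=O)(=O)C(F)(F)F)c(C[C@@H](C)NC(=O)OC(C)(C)C)ccc1Cl | intermediate
21 | tert-butyl N-[(2R)-1-[4-chloro-2-(1-ethoxyethenyl)-3-methoxyphenyl]propan-2-yl]carbamate | COc1c(C(=C)OCC)c(C[C@@H](C)NC(=O)OC(C)(C)C)ccc1Cl | intermediate
22 | tert-butyl N-[(2R)-1-(2-acetyl-4-chloro-3-methoxyphenyl)propan-2-yl]carbamate | COc1c(C(C)=O)c(C[C@@H](C)NC(=O)OC(C)(C)C)ccc1Cl | intermediate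
23 | tert-butyl N-[(2R)-1-[2-acetyl-4-(4,5-dimethoxy-2-methylnaphthalen-1-yl)-3-methoxyphenyl]propan-2-yl]carbamate (both atropo-diastereomers) | COc1c(C(C)=O)c(C[C@@H](C)NC(=O)OC(C)(C)C)ccc1-c1c(C)cc(OC)c2c(OC)cccc12 | intermediate
24 | 1-[6-[(2R)-2-aminopropyl]-3-(4,5-dimethoxy-2-methylnaphthalen-1-yl)-2-methoxyphenyl]ethan-1-one | COc1c(C(C)=O)c(C[C@@H](C)N)ccc1-c1c(C)cc(OC)c2c(OC)cccc12 | intermediate
25 | (3R)-7-(4,5-dimethoxy-2-methylnaphthalen-1-yl)-8-methoxy-1,3-dimethyl-3,4-dihydroisoquinoline | COc1c(-c2c(C)cc(OC)c3c(OC)cccc23)ccc2c1C(C)=N[C@H](C)C2 | target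

**Step count and risks**

Total step count: 15. Longest linear sequence: 9 steps (13 → 25, steps 7–15); the naphthalene branch (1 → 12, steps 1–6) joins at step 14.

Steps most likely to fail:

1. Step 11 (the transaminase may not accept the 2,3,4-trisubstituted, triflate-bearing arylacetone, or may stall at low conversion). The fallback sets out from 18 and comes back at 19. A Prelog-selective ketoreductase (alcohol dehydrogenase; NADP+ recycled by i-PrOH, pH 7 buffer, 30 °C) reduces 18 to 3-chloro-6-[(2S)-2-hydroxypropyl]-2-methoxyphenyl trifluoromethanesulfonate F1. Mitsunobu azidation with inversion (PPh3, DIAD, diphenylphosphoryl azide, THF, 0 °C → rt) gives 6-[(2R)-2-azidopropyl]-3-chloro-2-methoxyphenyl trifluoromethanesulfonate F2. Staudinger reduction (PPh3, THF/H2O, 50 °C) gives amine 19.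

2. Step 13 (the triflate is flanked by two ortho substituents, so the coupling with the stannane may be slow or incomplete). The fallback sets out from 20 and comes back at 22. It replaces the tin transmetalation by a Heck insertion: 20 and butyl vinyl ether with Pd(OAc)2, 1,3-bis(diphenylphosphino)propane and Et3N in DMF at 100 °C react by the cationic pathway open to triflates, which arylates the internal carbon of the electron-rich alkene. This gives tert-butyl N-[(2R)-1-[2-(1-butoxyethenyl)-4-chloro-3-methoxyphenyl]propan-2-yl]carbamate F3, which 1 M aq HCl in THF at rt hydrolyses to 22.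

3. Step 14 (the doubly ortho-substituted, electron-rich boronic acid 12 may protodeboronate faster than it couples with the aryl chloride). The fallback sets out from 22 and comes back at 23, with the polarity of the coupling reversed. Miyaura borylation of the chloride (Pd2(dba)3, XPhos, B2pin2, KOAc, 1,4-dioxane, 100 °C) gives tert-butyl N-[(2R)-1-[2-acetyl-3-methoxy-4-(4,4,5,5-tetramethyl-1,3,2-dioxaborolan-2-yl)phenyl]propan-2-yl]carbamate F4, a boronate with only one ortho substituent. F4 is coupled with bromide 9 (Pd(OAc)2, SPhos, K3PO4, toluene/H2O, 100 °C) to give 23; step 6 is then not needed.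

**Further compounds**

F1 | step 11 | 3-chloro-6-[(2S)-2-hydroxypropyl]-2-methoxyphenyl trifluoromethanesulfonate | COc1c(OS(=O)(=O)C(F)(F)F)c(C[C@H](C)O)ccc1Cl
F2 | step 11 | 6-[(2R)-2-azidopropyl]-3-chloro-2-methoxyphenyl trifluoromethanesulfonate | COc1c(OS(=O)(=O)C(F)(F)F)c(C[C@@H](C)N=[N+]=[N-])ccc1Cl
F3 | step 13 | tert-butyl N-[(2R)-1-[2-(1-butoxyethenyl)-4-chloro-3-methoxyphenyl]propan-2-yl]carbamate | COc1c(C(=C)OCCCC)c(C[C@@H](C)NC(=O)OC(C)(C)C)ccc1Cl
F4 | step 14 | tert-butyl N-[(2R)-1-[2-acetyl-3-methoxy-4-(4,4,5,5-tetramethyl-1,3,2-dioxaborolan-2-yl)phenyl]propan-2-yl]carbamate | COc1c(C(C)=O)c(C[C@@H](C)NC(=O)OC(C)(C)C)ccc1B1OC(C)(C)C(C)(C)O1
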